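**Retrosynthetic overview**
- The strategy rests on the fully substituted benzo ring C4a–C5(OH)–C6(Me)–C7(OH)–C8(Me)–C8a(O1). Its oxygens sit on alternate carbons, which is the pattern a vinylketene/ynol ether benzannulation delivers, and its C4a=C8a edge can be taken from the C3=C2 bond of a 2-acyl-4-pyranone.
- Target 22 comes from 7-O-silyl chromone 21 by desilylation. 21 comes from diazo ketone 13 and siloxypropyne 17: the Wolff shift makes C8–C8a, the (2+2) makes C5–C6 and C7–C8, the 4π opening breaks C5–C8, and the 6π closure makes C4a–C5.
- 13 comes from pyranone acid chloride 10 and diazoethane 12. 10 is reached from pyranone ester 8, which comes from triketo ester 7 by cyclodehydration.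
- 7 comes from nonadecane-2,4-dione 4 and diethyl oxalate 5; 4 comes from acetylacetone 1 and 1-bromotetradecane 2; 17 comes from ethyl acetate 14 by ynolate homologation and O-silylation.
- Ring order: the 4-pyranone ring is made first (step 3), and the benzene ring is then annulated onto its C2=C3 bond (step 9), which completes the chromone.

Key step: step 9

Remark: the target is achiral and is treated as the 4-oxo (chromone) tautomer; racemic intermediates are drawn without stereodescriptors, and diazoethane is handled only as a cold, dilute ethereal solution.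

**Step 1**
Reactants: 1 acetylacetone (pentane-2,4-dione); 2 1-bromotetradecane
Product: 4 nonadecane-2,4-dione, via dilithium pentane-2,4-dione dianion 3 (not isolated)
Conditions: LiN(i-Pr)2 (2.2 equiv), THF, −78 → 0 °C; then 2 (0.9 equiv), 0 °C → rt; 1 M HCl
Reagents that add atoms: none
Why: Double deprotonation gives the 1,3-dianion of the β-diketone, whose terminal methyl-derived carbanion is far more nucleophilic than the internal enolate carbon and should undergo clean SN2 C-alkylation with the primary bromide (γ-alkylation of a β-diketone dianion), installing the C15 chain on one carbonyl.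

**Step 2**
Reactants: 4 nonadecane-2,4-dione; 5 diethyl oxalate
Product: 7 ethyl 2,4,6-trioxohenicosanoate, via dilithium nonadecane-2,4-dione dianion 6 (not isolated)
Conditions: LiN(i-Pr)2 (2.2 equiv), THF, −78 → 0 °C; then cannulated into 5 (1.5 equiv), THF, −78 → 0 °C; 1 M HCl
Reagents that add atoms: none
Why: The second, kinetic deprotonation of 4 should occur at the C1 methyl rather than the C5 methylene, and the resulting terminal carbanion is acylated by the non-enolisable oxalate (crossed Claisen acylation of a β-diketone dianion), with inverse addition into excess oxalate holding back a second addition.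

**Step 3**
Reactants: 7 ethyl 2,4,6-trioxohenicosanoate
Product: 8 ethyl 4-oxo-6-pentadecyl-4H-pyran-2-carboxylate
Conditions: p-TsOH·H2O (cat.), toluene, reflux, Dean–Stark
Reagents that add atoms: none
Why: Acid-catalysed cyclodehydration of a 1,3,5-tricarbonyl chain, in which the C6 enol oxygen adds to the C2 keto group and water is lost, should give the cross-conjugated 4-pyranone, the only six-membered oxacycle open to this chain, with the ethyl ester untouched.

**Step 4**
Reactants: 8 ethyl 4-oxo-6-pentadecyl-4H-pyran-2-carboxylate
Product: 9 4-oxo-6-pentadecyl-4H-pyran-2-carboxylic acid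
Conditions: 6 M HCl, AcOH, 100 °C
Reagents that add atoms: water, O
Why: Acid-catalysed ester hydrolysis is chosen because the protonated 4-pyranone ring is inert to hot aqueous acid, whereas hydroxide would open it by conjugate attack at C2 or C6.

**Step 5**
Reactants: 9 4-oxo-6-pentadecyl-4H-pyran-2-carboxylic acid
Product: 10 4-oxo-6-pentadecyl-4H-pyran-2-carbonyl chloride
Conditions: SOCl2 (neat), 70 °C; volatiles removed, toluene chase; used crude
Reagents that add atoms: thionyl chloride, O=S(Cl)Cl
Why: Standard acid chloride formation through the chlorosulfite; the weakly nucleophilic vinylogous-ester carbonyl of the pyranone should be returned unchanged once SO2 and HCl are stripped off.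

**Step 6**
Reactants: 11 N-ethyl-N-nitrosourea
Product: 12 diazoethane (dried ethereal solution)
Conditions: 50% aq. KOH, Et2O, −10 → 0 °C; ether layer decanted and dried over KOH pellets; used at once
Reagents that add atoms: none
Why: Base-induced fragmentation of an N-alkyl-N-nitrosourea through the diazotate is the standard source of a higher diazoalkane, with cyanate and water staying in the aqueous phase.

**Step 7**
Reactants: 10 4-oxo-6-pentadecyl-4H-pyran-2-carbonyl chloride; 12 diazoethane
Product: 13 2-(2-diazopropanoyl)-6-pentadecyl-4H-pyran-4-one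
Conditions: 12 (3 equiv, Et2O), 10 in THF added dropwise, −20 → 0 °C; excess 12 removed in a stream of N2; chromatography on Et3N-deactivated silica
Reagents that add atoms: none
Why: C-acylation of a diazoalkane by an acid chloride that has no α-hydrogen (Arndt–Eistert-type diazo ketone synthesis) should be fast at low temperature, and a second equivalent of diazoethane takes up the HCl so that the α-chloro ketone is not formed.

**Step 8**
Reactants: 14 ethyl acetate
Product: 17 1-(triisopropylsilyloxy)prop-1-yne, via lithium dibromoenolate 15 (not isolated), via lithium propynolate 16 (not isolated)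
Conditions: CH2Br2, LiTMP (lithium 2,2,6,6-tetramethylpiperidide), THF, −78 °C; then 14; then LiN(SiMe3)2, −78 °C; then n-BuLi, −78 °C → rt; then i-Pr3SiCl, −78 °C → rt; distillation
Reagents that add atoms: dibromomethane, BrCBr; triisopropylsilyl chloride, CC(C)[Si](Cl)(C(C)C)C(C)C
Why: Kowalski ester homologation, in which dibromomethyllithium adds to the ester, the derived dibromo enolate 15 undergoes Br/Li exchange and a carbenoid 1,2-shift to ynolate 16, and the bulky silyl chloride traps 16 on oxygen to give the siloxyalkyne.

**Step 9**
Reactants: 13 2-(2-diazopropanoyl)-6-pentadecyl-4H-pyran-4-one; 17 1-(triisopropylsilyloxy)prop-1-yne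
Product: 21 5-hydroxy-6,8-dimethyl-2-pentadecyl-7-(triisopropylsilyloxy)-4H-chromen-4-one, via pyranonyl methyl ketene 18 (not isolated), via siloxycyclobutenone 19 (not isolated), via dienylketene 20 (not isolated)
Conditions: 17 (2 equiv), degassed ClCH2CH2Cl, hν 365 nm (Pyrex), rt until N2 evolution ends; then 80 °C
Reagents that add atoms: none
Why: Light expels N2 from 13 and the pyranon-2-yl group shifts from the carbonyl carbon to the carbene carbon (Wolff rearrangement, creating the future C8–C8a bond) to give ketene 18, whose carbonyl carbon is attacked by the nucleophilic, methyl-bearing carbon of 17 so that a (2+2) cycloaddition closes the four-membered ring of 19 (forming C5–C6 and C7–C8). Heating opens 19 by reversible conrotatory 4π electrocyclic cleavage of the old carbonyl-to-diazo-carbon bond (C5–C8) to dienylketene 20, and the benzene ring is then closed by thermal disrotatory 6π electrocyclisation of the ketene carbon onto pyranone C3 (forming C4a–C5), after which enolisation of the cyclohexadienone gives the C5 phenol and restores the pyranone as the chromone ring. The closest known reaction type is the second-generation Danheiser benzannulation of unsaturated and heteroaryl α-diazo ketones with siloxyalkynes, with the pyranone C2=C3 bond here serving as the vinyl unit of the ketene. No stereocentre survives, since the quaternary carbon of racemic 19 becomes sp2 C8, and because the ring opening of 19 is reversible the geometry of 20 needed for closure (pyranonyl cis to the ketene arm) is drained off productively. The selectivity needed is regiochemical, namely the siloxy carbon bonded to the methyl-bearing ketene carbon (C7 next to C8) and closure only at C3, and it is secured by the polarisation of the ynol ether and by C3 being the only ring carbon adjacent to the ketene-bearing C2. Irradiation at 365 nm, outside the strong pyranone absorption, is chosen to favour the Wolff shift over pyranone photoisomerisation and carbene 1,2-hydrogen shift, and aromatisation together with the C5-OH to C4=O hydrogen bond supplies the driving force.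

**Step 10**
Reactants: 21 5-hydroxy-6,8-dimethyl-2-pentadecyl-7-(triisopropylsilyloxy)-4H-chromen-4-one
Product: 22 5,7-dihydroxy-6,8-dimethyl-2-pentadecyl-4H-chromen-4-one (target)
Conditions: Bu4NF (1.2 equiv), AcOH (1.2 equiv), THF, 0 °C → rt
Reagents that add atoms: none
Why: Fluoride-induced Si–O cleavage of an aryl silyl ether, driven by Si–F bond formation and buffered with acetic acid so that the chromone never meets a strongly basic medium, should free the C7 phenol without touching anything else.

**Compound list**
1 | acetylacetone (pentane-2,4-dione) | CC(=O)CC(C)=O | starting material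
2 | 1-bromotetradecane | CCCCCCCCCCCCCCBr | starting material
3 | dilithium pentane-2,4-dione 1,3-dianion | [Li+].[Li+].C=C([O-])C=C(C)[O-] | intermediate
4 | nonadecane-2,4-dione | CCCCCCCCCCCCCCCC(=O)CC(C)=O | intermediate
5 | diethyl oxalate | CCOC(=O)C(=O)OCC | starting material
6 | dilithium nonadecane-2,4-dione 1,3-dianion | [Li+].[Li+].C=C([O-])C=C([O-])CCCCCCCCCCCCCCC | intermediate
7 | ethyl 2,4,6-trioxohenicosanoate | CCCCCCCCCCCCCCCC(=O)CC(=O)CC(=O)C(=O)OCC | intermediate
8 | ethyl 4-oxo-6-pentadecyl-4H-pyran-2-carboxylate | CCCCCCCCCCCCCCCc1cc(=O)cc(C(=O)OCC)o1 | intermediate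
9 | 4-oxo-6-pentadecyl-4H-pyran-2-carboxylic acid | CCCCCCCCCCCCCCCc1cc(=O)cc(C(=O)O)o1 | intermediate
10 | 4-oxo-6-pentadecyl-4H-pyran-2-carbonyl chloride | CCCCCCCCCCCCCCCc1cc(=O)cc(C(Cl)=O)o1 | intermediate
11 | N-ethyl-N-nitrosourea | CCN(N=O)C(N)=O | starting material
12 | diazoethane | CC=[N+]=[N-] | intermediate
13 | 2-(2-diazopropanoyl)-6-pentadecyl-4H-pyran-4-one | CCCCCCCCCCCCCCCc1cc(=O)cc(C(=O)C(C)=[N+]=[N-])o1 | intermediate
14 | ethyl acetate | CCOC(C)=O | starting material
15 | lithium 1,1-dibromoprop-1-en-2-olate | [Li+].CC([O-])=C(Br)Br | intermediate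
16 | lithium prop-1-yn-1-olate | [Li+].CC#C[O-] | intermediate
17 | 1-(triisopropylsilyloxy)prop-1-yne | CC#CO[Si](C(C)C)(C(C)C)C(C)C | intermediate
18 | 2-(4-oxo-6-pentadecyl-4H-pyran-2-yl)prop-1-en-1-one (pyranonyl methyl ketene) | CCCCCCCCCCCCCCCc1cc(=O)cc(C(C)=C=O)o1 | intermediate
19 | 2,4-dimethyl-4-(4-oxo-6-pentadecyl-4H-pyran-2-yl)-3-(triisopropylsilyloxy)cyclobut-2-en-1-one (racemic) | CCCCCCCCCCCCCCCc1cc(=O)cc(C2(C)C(=O)C(C)=C2O[Si](C(C)C)(C(C)C)C(C)C)o1 | intermediate
20 | (3E)-2,4-dimethyl-4-(4-oxo-6-pentadecyl-4H-pyran-2-yl)-3-(triisopropylsilyloxy)buta-1,3-dien-1-one (pyranonyl cis to the ketene arm) | CCCCCCCCCCCCCCCc1cc(=O)cc(o1)/C(C)=C(O[Si](C(C)C)(C(C)C)C(C)C)\C(C)=C=O | intermediate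
21 | 5-hydroxy-6,8-dimethyl-2-pentadecyl-7-(triisopropylsilyloxy)-4H-chromen-4-one | CCCCCCCCCCCCCCCc1cc(=O)c2c(O)c(C)c(O[Si](C(C)C)(C(C)C)C(C)C)c(C)c2o1 | intermediate
22 | 5,7-dihydroxy-6,8-dimethyl-2-pentadecyl-4H-chromen-4-one | CCCCCCCCCCCCCCCc1cc(=O)c2c(O)c(C)c(O)c(C)c2o1 | target

**Step count**
Total step count: 10.
Longest linear sequence: 8 steps (steps 1, 2, 3, 4, 5, 7, 9, 10, from acetylacetone); steps 6 and 8 are one-step side branches.

**Steps most likely to fail**

Step 9. Light absorption by the pyranone chromophore (photoisomerisation of the ring or of the chromone product) and loss of the ketene before it meets the alkyne may outrun the cascade. The fallback generates the same ketene in the dark and sets out from 13. Silver benzoate (AgOCOPh, cat.) and Et3N in THF/H2O at rt with exclusion of light should effect the Wolff shift with capture by water (Arndt–Eistert homologation) to give racemic 2-(4-oxo-6-pentadecyl-4H-pyran-2-yl)propanoic acid F1. SOCl2 at 60 °C then gives 2-(4-oxo-6-pentadecyl-4H-pyran-2-yl)propanoyl chloride F2. Slow addition of Et3N to F2 and 17 in toluene at rt dehydrochlorinates F2 to ketene 18, which is trapped by (2+2) cycloaddition to cyclobutenone 19. Heating the same solution at 80–110 °C carries 19 through 20 to 21, where the route is rejoined.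

Step 7. Dipolar cycloaddition of diazoethane across the electron-poor C2=C3 bond of the acyl pyranone, or HCl capture of the product, may compete with C-acylation. The fallback introduces the diazo group by diazo transfer instead and sets out from 10. Coupling of 10 with Et2Zn under Pd(PPh3)4 catalysis in THF/toluene at 0 °C (Negishi acylation) should give 2-propanoyl-6-pentadecyl-4H-pyran-4-one F3. Enolisation with LiN(SiMe3)2 and CF3CO2CH2CF3 in THF at −78 °C gives 4,4,4-trifluoro-2-methyl-1-(4-oxo-6-pentadecyl-4H-pyran-2-yl)butane-1,3-dione F4. Treatment of F4 with MeSO2N3, Et3N and H2O in MeCN at rt (detrifluoroacetylative diazo transfer) returns to the route at 13.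

Step 2. Over-addition of the dianion to the very electrophilic keto ester carbonyl of the product, and proton transfer from product to unreacted dianion, may erode the acylation. The fallback brings in the carboxyl carbon as a masked aldehyde and sets out from 4. Dianion 6 is acylated with ethyl diethoxyacetate (THF, −78 → 0 °C) to give 1,1-diethoxyhenicosane-2,4,6-trione F5. Aqueous HCl/AcOH at 60 °C closes the pyranone and unmasks the acetal to give 4-oxo-6-pentadecyl-4H-pyran-2-carbaldehyde F6. Pinnick oxidation (NaClO2, NaH2PO4, 2-methyl-2-butene, t-BuOH/H2O, rt) then gives acid 9, where the route is rejoined.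

**Further compounds**
F1 | step 9 | 2-(4-oxo-6-pentadecyl-4H-pyran-2-yl)propanoic acid (racemic) | CCCCCCCCCCCCCCCc1cc(=O)cc(C(C)C(=O)O)o1
F2 | step 9 | 2-(4-oxo-6-pentadecyl-4H-pyran-2-yl)propanoyl chloride (racemic) | CCCCCCCCCCCCCCCc1cc(=O)cc(C(C)C(=O)Cl)o1
F3 | step 7 | 2-propanoyl-6-pentadecyl-4H-pyran-4-one | CCCCCCCCCCCCCCCc1cc(=O)cc(C(=O)CC)o1
F4 | step 7 | 4,4,4-trifluoro-2-methyl-1-(4-oxo-6-pentadecyl-4H-pyran-2-yl)butane-1,3-dione (racemic) | CCCCCCCCCCCCCCCc1cc(=O)cc(C(=O)C(C)C(=O)C(F)(F)F)o1
F5 | step 2 | 1,1-diethoxyhenicosane-2,4,6-trione | CCCCCCCCCCCCCCCC(=O)CC(=O)CC(=O)C(OCC)OCC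
F6 | step 2 | 4-oxo-6-pentadecyl-4H-pyran-2-carbaldehyde | CCCCCCCCCCCCCCCc1cc(=O)cc(C=O)o1
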